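**Plan**
1. Numbering used: C1 (CO2H) to C14 (CHPh) along the chain; the 1,2-dioxane is O1–O2–C3–C4–C5–C6, with O1 on C6. Descriptors inside intermediate names follow each compound's own numbering.
2. Retrosynthesis: C10–C11 is cut last, giving alkenyl iodide 25 (finished 1,2-dioxane) and homoallylic iodide 8. In 25 the cuts are C2–C3 (ring peroxycarbenium ion + silyl ketene acetal), O2–C3 and O1–C6 (C6 hydroperoxide + C3 aldehyde), C9=C10 (Takai), C6–C7 (Negishi) and C4–C5 (Evans alkylation).
3. Forward: the open chain C3–C10 is assembled, O1–O2 is put on C6 by cobalt-mediated hydroperoxysilylation, the ring is closed as a C3 peroxyacetal, C2–C1 are added at C3, the two halves are joined at C10–C11, and the ester is hydrolysed.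
4. Stereochemistry: C12 and C4 come from Evans alkylations, C8 from methyl (2R)-3-hydroxy-2-methylpropanoate, and C3 from axial attack on a ring peroxycarbenium ion locked by the cis C4/C6 methyl groups. C6 is formed without control; the 6S epimer is taken by chromatography at 25. Both E alkenes are carried with retention.
5. Enabling feature: C10 is a vinylic CH of the E C9=C10 alkene, insulated from the ring by sp3 C7 and C8; C11 is a primary CH2; O1–O2 lies between quaternary C6 and branched C3. A palladium-catalysed sp2–sp3 union can therefore be run on the intact peroxide.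

Key step: step 15

**Route**

Step 1
Reactants: 1 (3E)-4-phenylbut-3-enoic acid; 2 (4R)-4-benzyl-1,3-oxazolidin-2-one
Product: 4 (4R)-4-benzyl-3-[(3E)-4-phenylbut-3-enoyl]-1,3-oxazolidin-2-one, via mixed pivalic anhydride 3 (not isolated)
Conditions: PivCl, Et3N, THF, -20 °C; then LiCl, 2, -20 °C to rt
Reagents that add atoms: none
Why: N-acylation through the mixed anhydride under the mild LiCl/Et3N protocol should attach the auxiliary without moving the styrenyl double bond, which stays conjugated with the arene.

Step 2
Reactants: 4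
Product: 6 (4R)-4-benzyl-3-[(2R,3E)-2-methyl-4-phenylbut-3-enoyl]-1,3-oxazolidin-2-one, via sodium dienolate 5 (not isolated)
Conditions: NaN(SiMe3)2 (1.05 equiv), THF, -78 °C; MeI, -78 °C
Reagents that add atoms: iodomethane, CI
Why: Evans alkylation, in which the chelated Z dienolate should be methylated at its α-carbon (kinetic site for metal dienolates) on the face opposite the benzyl group, setting C12 (2R in this imide).

Step 3
Reactants: 6
Product: 7 (2R,3E)-2-methyl-4-phenylbut-3-en-1-ol
Conditions: LiBH4, MeOH (1 equiv), Et2O, 0 °C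
Reagents that add atoms: none
Why: Reductive removal of the auxiliary with LiBH4 is not basic enough to epimerise the allylic α-stereocenter and should leave the styrene untouched.

Step 4
Reactants: 7
Product: 8 [(1E,3R)-4-iodo-3-methylbut-1-en-1-yl]benzene
Conditions: I2, PPh3, imidazole, CH2Cl2, 0 °C to rt
Reagents that add atoms: iodine, II
Why: Appel-type iodination is an SN2 displacement at the primary carbon C11 and does not involve the C12 stereocenter.

Step 5
Reactants: 9 (4R)-4-benzyl-3-propanoyl-1,3-oxazolidin-2-one; 10 2,3-dibromoprop-1-ene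
Product: 12 (4R)-4-benzyl-3-[(2S)-4-bromo-2-methylpent-4-enoyl]-1,3-oxazolidin-2-one, via sodium enolate 11 (not isolated)
Conditions: NaN(SiMe3)2, THF, -78 °C; 10 (3 equiv), -78 to -40 °C
Reagents that add atoms: none
Why: Evans alkylation by the allylic bromide (the vinylic bromide is inert) on the enolate face opposite the benzyl group sets C4 (2S in this imide) and brings in C5, C6 and the future C6 methyl carbon.

Step 6
Reactants: 12
Product: 13 (2S)-4-bromo-2-methylpent-4-en-1-ol
Conditions: LiBH4, MeOH (1 equiv), Et2O, 0 °C
Reagents that add atoms: none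
Why: LiBH4 cleaves the imide to the primary alcohol (C3) without touching the alkenyl bromide or the α-stereocenter.

Step 7
Reactants: 14 methyl (2R)-3-hydroxy-2-methylpropanoate
Product: 15 methyl (2S)-3-iodo-2-methylpropanoate
Conditions: I2, PPh3, imidazole, CH2Cl2, 0 °C
Reagents that add atoms: iodine, II
Why: Appel-type iodination at the primary carbon (C7) keeps the chiral-pool stereocenter (C8), whose descriptor changes only because CH2I outranks the ester carbon.

Step 8
Reactants: 15; 13
Product: 17 methyl (2R,6S)-7-hydroxy-2,6-dimethyl-4-methylideneheptanoate, via organozinc iodide 16 (not isolated)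
Conditions: 15, Zn dust, LiCl, THF, 25 °C; then 13, Pd(OAc)2 (2 mol %), SPhos (4 mol %), THF, 25 °C (2.2 equiv of 16)
Reagents that add atoms: none
Why: Negishi coupling of the β-zincio ester (zinc insertion leaves C8 untouched) with the 2-bromoalkene forms C6–C7 and the 1,1-disubstituted C6 alkene, and alkylzinc halides are protonated only slowly by a free hydroxy group.

Step 9
Reactants: 17
Product: 18 (2R,6S)-7-hydroxy-2,6-dimethyl-4-methylideneheptanal
Conditions: i-Bu2AlH (2.2 equiv), CH2Cl2, -78 °C; aqueous work-up
Reagents that add atoms: none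
Why: The tetrahedral aluminium intermediate is stable at -78 °C, so the ester (C9) should stop at the aldehyde without epimerising C8.

Step 10
Reactants: 18
Product: 19 (2S,6R,7E)-8-iodo-2,6-dimethyl-4-methylideneoct-7-en-1-ol
Conditions: CrCl2 (8 equiv), CHI3 (3 equiv), THF/1,4-dioxane, 0 °C to rt
Reagents that add atoms: iodoform, IC(I)I
Why: Takai olefination through a geminal dichromium species should give the E iodoalkene (C9=C10) from an α-branched aldehyde, tolerates the free alcohol and is not basic enough to epimerise C8.

Step 11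
Reactants: 19
Product: 20 (2S,6R,7E)-8-iodo-2,4,6-trimethyl-4-[(triethylsilyl)peroxy]oct-7-en-1-ol (both epimers at skeleton C6)
Conditions: Co(thd)2 (10 mol %; thd = 2,2,6,6-tetramethylheptane-3,5-dionate), Et3SiH (2 equiv), O2 (1 atm), ClCH2CH2Cl, rt
Reagents that add atoms: dioxygen, O=O; triethylsilane, CC[SiH](CC)CC
Why: Mukaiyama–Isayama hydroperoxysilylation, in which hydrogen-atom transfer from a cobalt hydride to the 1,1-disubstituted alkene gives the tertiary C6 radical that is trapped by O2 and silylated (the E iodoalkene is a much poorer acceptor); the planar radical is remote from C4 and C8, so no facial control is expected and both C6 epimers are carried on.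

Step 12
Reactants: 20
Product: 21 (2S,6R,7E)-8-iodo-2,4,6-trimethyl-4-[(triethylsilyl)peroxy]oct-7-enal (both epimers at skeleton C6)
Conditions: Dess–Martin periodinane, NaHCO3, CH2Cl2, 0 °C
Reagents that add atoms: none
Why: Buffered Dess–Martin oxidation should convert the primary alcohol (C3) into the aldehyde under conditions that a silyl peroxide and the α-stereocenter C4 survive.

Step 13
Reactants: 21
Product: 23 (4S)-6-[(2R,3E)-4-iodo-2-methylbut-3-en-1-yl]-3-methoxy-4,6-dimethyl-1,2-dioxane (C3 anomers of both C6 epimers), via hydroperoxy aldehyde 22 (not isolated)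
Conditions: p-TsOH·H2O (10 mol %), MeOH/CH2Cl2 (1:4), 0 °C to rt
Reagents that add atoms: methanol, CO
Why: Acidic methanolysis removes the silyl group, the freed C6 hydroperoxide adds to the C3 aldehyde and the six-membered peroxyhemiacetal is converted into its methyl peroxyacetal, which closes the ring through O2–C3 without touching C6–O1 (the C3 configuration is irrelevant because C3 is ionised in the next step).

Step 14
Reactants: 23; 24 tert-butyl[(1-methoxyethenyl)oxy]dimethylsilane
Product: 25 methyl 2-[(3S,4S,6S)-6-[(2R,3E)-4-iodo-2-methylbut-3-en-1-yl]-4,6-dimethyl-1,2-dioxan-3-yl]acetate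
Conditions: 24 (2 equiv), TMSOTf (0.3 equiv), CH2Cl2, -78 °C; then chromatography (removal of the C6 epimer)
Reagents that add atoms: none
Why: Ionisation of the C3 methoxy group gives a ring peroxycarbenium ion (O2=C3) that is trapped by the silyl ketene acetal (Mukaiyama-type substitution of a cyclic peroxyacetal), and in the 6S series the half-chair with the C4 and C6 methyl groups pseudo-equatorial (the other one would hold them syn-diaxial) is attacked along the axial trajectory leading directly to a chair, which should place the new CH2CO2Me group on C3 cis to both methyl groups (3S).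

Step 15
Reactants: 8; 25
Product: 28 methyl 2-[(3S,4S,6S)-4,6-dimethyl-6-[(2R,3E,6S,7E)-2,6-dimethyl-8-phenylocta-3,7-dien-1-yl]-1,2-dioxan-3-yl]acetate, via alkyllithium 26 (not isolated), via alkylzinc chloride 27 (not isolated)
Conditions: 8 (1.5 equiv), t-BuLi (3.1 equiv), Et2O/pentane, -78 °C, 5 min; ZnCl2 (1.7 equiv, THF), -78 °C to rt; then 25 (1.0 equiv), PdCl2(dppf) (5 mol %), THF, rt, dark
Reagents that add atoms: none
Why: Iodine–lithium exchange on 8 and immediate transmetalation give alkylzinc chloride 27; zerovalent palladium formed from PdCl2(dppf) inserts into the C10–I bond of 25 with retention of the E geometry, the C11 alkyl group passes from zinc to palladium, and reductive elimination forms C10–C11. The closest known reaction type is the Negishi alkyl–alkenyl coupling of an alkylzinc made from a primary iodide with an E iodoalkene, a type that has been run on alkenyl halides carrying cyclic peroxides. No ring is closed and no stereocenter is created: C3, C4, C6, C8 and C12 are only carried through, and the C9=C10 geometry is fixed by the stereoretentive oxidative addition. The step needs chemoselectivity for C(sp2)–I over O1–O2, which should be secured by the much faster insertion into the unhindered alkenyl iodide, by the shielding of the peroxide between quaternary C6 and branched C3, by the absence of base (no Kornblum–DeLaMare cleavage at C3–H, no enolisation at C2) and by the inertness of an alkylzinc toward the methyl ester. It also needs constitutional fidelity at C11, where a radical or a long-lived carbanion could close 3-exo onto the C13=C14 styrene and reopen with a 1,2-vinyl shift; the alkyllithium lives only minutes at -78 °C in a weakly coordinating medium before it is held in a covalent C–Zn bond. β-Hydride elimination toward C12 should be outrun by reductive elimination from the wide-bite-angle dppf complex.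

Step 16
Reactants: 28
Product: 29 2-[(3S,4S,6S)-4,6-dimethyl-6-[(2R,3E,6S,7E)-2,6-dimethyl-8-phenylocta-3,7-dien-1-yl]-1,2-dioxan-3-yl]acetic acid
Conditions: LiOH·H2O (3 equiv), THF/MeOH/H2O, 0 °C to rt; then 1 M HCl to pH 3
Reagents that add atoms: lithium hydroxide, [Li+].[OH-]
Why: Saponification of the methyl ester at low temperature should be faster than deprotonation at C2 or C3, so the β-peroxy ester is hydrolysed without retro-conjugate ring opening or base-induced peroxide fragmentation.

**Compound list**
1 | (3E)-4-phenylbut-3-enoic acid | OC(=O)C/C=C/c1ccccc1 | starting material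
2 | (4R)-4-benzyl-1,3-oxazolidin-2-one | O=C1OC[C@@H](Cc2ccccc2)N1 | starting material
3 | (3E)-4-phenylbut-3-enoic pivalic anhydride | CC(C)(C)C(=O)OC(=O)C/C=C/c1ccccc1 | intermediate
4 | (4R)-4-benzyl-3-[(3E)-4-phenylbut-3-enoyl]-1,3-oxazolidin-2-one | O=C(C/C=C/c1ccccc1)N1[C@H](Cc2ccccc2)COC1=O | intermediate
5 | sodium (1Z,3E)-1-[(4R)-4-benzyl-2-oxo-1,3-oxazolidin-3-yl]-4-phenylbuta-1,3-dien-1-olate | [Na+].C(/[O-])(N1[C@H](Cc2ccccc2)COC1=O)=C/C=C/c1ccccc1 | intermediate
6 | (4R)-4-benzyl-3-[(2R,3E)-2-methyl-4-phenylbut-3-enoyl]-1,3-oxazolidin-2-one | C[C@H](/C=C/c1ccccc1)C(=O)N1[C@H](Cc2ccccc2)COC1=O | intermediate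
7 | (2R,3E)-2-methyl-4-phenylbut-3-en-1-ol | C[C@H](/C=C/c1ccccc1)CO | intermediate
8 | [(1E,3R)-4-iodo-3-methylbut-1-en-1-yl]benzene | C[C@H](/C=C/c1ccccc1)CI | intermediate
9 | (4R)-4-benzyl-3-propanoyl-1,3-oxazolidin-2-one | CCC(=O)N1[C@H](Cc2ccccc2)COC1=O | starting material
10 | 2,3-dibromoprop-1-ene | C=C(Br)CBr | starting material
11 | sodium (1Z)-1-[(4R)-4-benzyl-2-oxo-1,3-oxazolidin-3-yl]prop-1-en-1-olate | [Na+].C(/[O-])(N1[C@H](Cc2ccccc2)COC1=O)=C/C | intermediate
12 | (4R)-4-benzyl-3-[(2S)-4-bromo-2-methylpent-4-enoyl]-1,3-oxazolidin-2-one | C=C(Br)C[C@H](C)C(=O)N1[C@H](Cc2ccccc2)COC1=O | intermediate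
13 | (2S)-4-bromo-2-methylpent-4-en-1-ol | C=C(Br)C[C@H](C)CO | intermediate
14 | methyl (2R)-3-hydroxy-2-methylpropanoate | COC(=O)[C@H](C)CO | starting material
15 | methyl (2S)-3-iodo-2-methylpropanoate | COC(=O)[C@H](C)CI | intermediate
16 | iodo[(2S)-3-methoxy-2-methyl-3-oxopropyl]zinc | COC(=O)[C@H](C)C[Zn]I | intermediate
17 | methyl (2R,6S)-7-hydroxy-2,6-dimethyl-4-methylideneheptanoate | COC(=O)[C@H](C)CC(=C)C[C@H](C)CO | intermediate
18 | (2R,6S)-7-hydroxy-2,6-dimethyl-4-methylideneheptanal | O=C[C@H](C)CC(=C)C[C@H](C)CO | intermediate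
19 | (2S,6R,7E)-8-iodo-2,6-dimethyl-4-methylideneoct-7-en-1-ol | I/C=C/[C@H](C)CC(=C)C[C@H](C)CO | intermediate
20 | (2S,6R,7E)-8-iodo-2,4,6-trimethyl-4-[(triethylsilyl)peroxy]oct-7-en-1-ol, both epimers at the peroxide carbon | I/C=C/[C@H](C)CC(C)(OO[Si](CC)(CC)CC)C[C@H](C)CO | intermediate
21 | (2S,6R,7E)-8-iodo-2,4,6-trimethyl-4-[(triethylsilyl)peroxy]oct-7-enal, both epimers at the peroxide carbon | I/C=C/[C@H](C)CC(C)(OO[Si](CC)(CC)CC)C[C@H](C)C=O | intermediate
22 | (2S,6R,7E)-4-hydroperoxy-8-iodo-2,4,6-trimethyloct-7-enal, both epimers at the peroxide carbon | I/C=C/[C@H](C)CC(C)(OO)C[C@H](C)C=O | intermediate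
23 | (4S)-6-[(2R,3E)-4-iodo-2-methylbut-3-en-1-yl]-3-methoxy-4,6-dimethyl-1,2-dioxane, mixture at C3 and C6 | I/C=C/[C@H](C)CC1(C)C[C@H](C)C(OC)OO1 | intermediate
24 | tert-butyl[(1-methoxyethenyl)oxy]dimethylsilane | C=C(OC)O[Si](C)(C)C(C)(C)C | starting material
25 | methyl 2-[(3S,4S,6S)-6-[(2R,3E)-4-iodo-2-methylbut-3-en-1-yl]-4,6-dimethyl-1,2-dioxan-3-yl]acetate | I/C=C/[C@H](C)C[C@@]1(C)C[C@H](C)[C@H](CC(=O)OC)OO1 | intermediate
26 | [(2S,3E)-2-methyl-4-phenylbut-3-en-1-yl]lithium | C[C@H](/C=C/c1ccccc1)C[Li] | intermediate
27 | chloro[(2R,3E)-2-methyl-4-phenylbut-3-en-1-yl]zinc | C[C@H](/C=C/c1ccccc1)C[Zn]Cl | intermediate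
28 | methyl 2-[(3S,4S,6S)-4,6-dimethyl-6-[(2R,3E,6S,7E)-2,6-dimethyl-8-phenylocta-3,7-dien-1-yl]-1,2-dioxan-3-yl]acetate | C[C@H](/C=C/c1ccccc1)C/C=C/[C@H](C)C[C@@]1(C)C[C@H](C)[C@H](CC(=O)OC)OO1 | intermediate
29 | 2-[(3S,4S,6S)-4,6-dimethyl-6-[(2R,3E,6S,7E)-2,6-dimethyl-8-phenylocta-3,7-dien-1-yl]-1,2-dioxan-3-yl]acetic acid | C[C@H](/C=C/c1ccccc1)C/C=C/[C@H](C)C[C@@]1(C)C[C@H](C)[C@H](CC(=O)O)OO1 | target

**Step count**
Total: 16 steps. Longest linear sequence: 11 steps (steps 5, 6 and 8 to 16).

**Steps most likely to fail**

Step 15. What may go wrong: reductive opening of the O1–O2 bond by zerovalent palladium or by the organozinc if transmetalation is slow, and partial 3-exo closure of the C11 carbanion onto the styrene before it is captured by zinc. Fallback: a boron-based union (B-alkyl Suzuki–Miyaura coupling). It sets out from 8. Iodine–lithium exchange (t-BuLi, Et2O, -78 °C) would be run with 9-methoxy-9-borabicyclo[3.3.1]nonane already present, so that the carbanion is trapped as it forms, giving lithium 9-methoxy-9-[(2S,3E)-2-methyl-4-phenylbut-3-en-1-yl]-9-boranuidabicyclo[3.3.1]nonane F1. This borate would be coupled with 25 (PdCl2(dppf), AsPh3, aqueous K3PO4, DMF, rt), where transmetalation from boron is fast and the borate is inert toward the peroxide. The fallback comes back to the route at 28.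

Step 11. What may go wrong: hydrogen-atom transfer to the C9=C10 iodoalkene or reductive loss of iodine under the cobalt hydride conditions, and over-reduction of the silyl peroxide to the tertiary alcohol. The absence of facial bias at C6 is accepted in the plan and handled by separation at 25. Fallback: the iodide is carried in masked form through the radical step. It sets out from 18. Chromium-mediated silyl-olefination (CrCl2, Me3SiCHBr2, THF) would give (2S,6R,7E)-2,6-dimethyl-4-methylidene-8-(trimethylsilyl)oct-7-en-1-ol F2. Hydroperoxysilylation as in step 11 would give (2S,6R,7E)-2,4,6-trimethyl-4-[(triethylsilyl)peroxy]-8-(trimethylsilyl)oct-7-en-1-ol F3. Ipso-iododesilylation with retention (N-iodosuccinimide, MeCN/ClCH2CN, 0 °C) comes back to the route at 20.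

Step 14. What may go wrong: attack on the peroxycarbenium ion through a twist-boat (poor facial selectivity at C3), Lewis-acid ionisation of the tertiary C6–O1 bond, or fragmentation of the cation. Fallback: ring closure by conjugate addition instead of substitution at C3. It sets out from 21. Wittig olefination with methyl (triphenylphosphoranylidene)acetate (CH2Cl2, rt) would give methyl (2E,4S,8R,9E)-10-iodo-4,6,8-trimethyl-6-[(triethylsilyl)peroxy]deca-2,9-dienoate F4. Desilylation with TBAF (THF, 0 °C) would release the peroxide anion, which closes the ring by 6-exo conjugate addition. This comes back to the route at 25, which would then have to be separated from its C3 epimers as well as its C6 epimers.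

**Further compounds**
F1 | step 15 | lithium 9-methoxy-9-[(2S,3E)-2-methyl-4-phenylbut-3-en-1-yl]-9-boranuidabicyclo[3.3.1]nonane | [Li+].C[C@H](/C=C/c1ccccc1)C[B-]1(OC)C2CCCC1CCC2
F2 | step 11 | (2S,6R,7E)-2,6-dimethyl-4-methylidene-8-(trimethylsilyl)oct-7-en-1-ol | C[Si](C)(C)/C=C/[C@H](C)CC(=C)C[C@H](C)CO
F3 | step 11 | (2S,6R,7E)-2,4,6-trimethyl-4-[(triethylsilyl)peroxy]-8-(trimethylsilyl)oct-7-en-1-ol, both epimers at the peroxide carbon | C[Si](C)(C)/C=C/[C@H](C)CC(C)(OO[Si](CC)(CC)CC)C[C@H](C)CO
F4 | step 14 | methyl (2E,4S,8R,9E)-10-iodo-4,6,8-trimethyl-6-[(triethylsilyl)peroxy]deca-2,9-dienoate, both epimers at the peroxide carbon | I/C=C/[C@H](C)CC(C)(OO[Si](CC)(CC)CC)C[C@H](C)/C=C/C(=O)OC
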